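## Structural features

The target is a drimane sesquiterpene ether of 7-hydroxycoumarin: a trans-fused decalin (ring A = C1–C5, C10; ring B = C5–C10; drimane numbering, kept for all intermediates) whose C9 carries the C11H2–O–aryl arm. Ring A bears the equatorial 3β-hydroxyl at C3 next to the gem-dimethyl carbon C4; the fusion has the angular methyl on quaternary C10 and a trans hydrogen at C5. Ring B holds a semicyclic conjugated diene, C6=C7 in the ring and C8=C12 exocyclic, so that C9 is allylic and also carries the aryloxymethyl group. Three stereocentres are contiguous (C5, C10, C9) and the fourth (C3) is insulated from them by C4; the SMILES is read as 3S,5R,9S,10S, that is 3β-OH, 5α-H, 9α-H, 10β-CH3. Fragile groups are the coumarin lactone (hydroxide, alkoxide), the C11 aryl ether (β-elimination through the doubly allylic H9) and the diene (acid-promoted double-bond migration, cycloaddition, oxidation). The real difficulty is quaternary C10 between two stereocentres, with the 1,3-diaxial C4/C10 methyl pair, together with a diene that a polyene cyclisation does not deliver and that is awkward to add later by dehydrogenation of C6–C7. The feature exploited is that the C6=C7–C8=C12 unit of ring B is exactly what a vinylallene leaves behind after a [4+2] cycloaddition with C5 and C8 as diene termini and C9=C10 as dienophile.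

## Logic of the disconnections

17 ⇒ 15 + 16. The C11–O bond is cut on the alkyl side. The aryl ether and the lactone are the base-sensitive parts, so they are joined last under neutral redox-condensation conditions. The terpenoid half is thereby free of the coumarin during the Lewis-acid and hydride steps. The forward step must select the primary C11–OH over the C3–OH and must not eliminate across C9–C11.

15 ⇒ 14 ⇒ 13. Bonds C5–C10 and C8–C9 are cut; this is the key disconnection. Ring B is the retron of a vinylallene Diels–Alder reaction: C6=C7 is the new alkene, C8=C12 the surviving allene bond, and C9=C10 with the C11 carbonyl the dienophile. The four-atom tether C4–C3–C2–C1 closes ring A in the same event. Two rings, the quaternary carbon, three stereocentres (C5, C9, C10) and the diene are all traded for an acyclic chain with one stereocentre. The forward step needs endo selectivity, an E dienophile and facial control from C3.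

13 ⇒ 12 ⇒ 10 + 11. The C11 aldehyde is taken back to the allylic alcohol so that the dienophile is unmasked only just before the cycloaddition. The C6–C7 bond is then cut between an (E)-alkenylboronate and a propargylic carbonate. The forward coupling must deliver the allene and not the alkyne, with retention of the E geometry.

10 ⇒ 9 ⇒ 7 + 8. The C11 acetate is reinstated, and the C5=C6 alkene is cut by cross-metathesis back to a vinyl group on C4. This demands reaction at a monosubstituted alkene beside a quaternary carbon, while the trisubstituted C9=C10 alkene stays untouched.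

7 ⇒ 6 ⇒ 3 + 4 (through 5). The C3–C4 bond is cut. A reverse prenylation of an aldehyde builds the gem-dimethyl carbon, the vinyl handle and the only stereocentre that is set by a reagent. This demands reagent-controlled facial selectivity and tolerance of the acetate.

3 ⇒ 2 ⇒ 1. The C3 aldehyde comes from oxidative excision of the distal alkene of 1, which supplies the E-configured C9=C10 alkene and C11 ready-made.

## Other disconnections considered

Alternative 1: the first that comes to mind. Cut C4–C5 and C9–C10: Lewis-acid or Cp2TiCl (trivalent titanium) opening of the epoxy-farnesyl ether A1, with bicyclisation to the 8(12)-ene A2. This sets all four stereocentres at once, but A2 lacks C6=C7. Cationic termination spreads over several alkene isomers and monocycles. The second double bond would have to be added by allylic oxidation at C7 and a regiochemically uncertain elimination, at least three further steps, on a substrate with a labile β-aryloxy group. The chosen plan makes the diene in the ring-forming event.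

Alternative 2: buy the decalin. Start from the annulation product A3, gem-dimethylate and reduce to the hydroxy decalone A4, then add C12 at C8, C11 at C9 and the C6=C7 bond one by one. The annulation solves only ring fusion and C10. Every ring-B feature, including the C9 stereocentre beside an exocyclic methylene, would come from a long linear series of functional-group operations. The step count would be roughly double that of the chosen route.

Alternative 3: cut C6=C7 by ring-closing ene–diene metathesis of the triene A5. The closure forms one bond and no stereocentre. A5 must already hold C3, C5, C10 and C9 on a fully substituted ring A, so it is about as hard to make as the target. Its 2-substituted diene can also close through C8=C12 to a five-membered ring. The chosen cycloaddition forms two bonds and three stereocentres from an acyclic chain.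

Key step: step 9

## Route

Step 1
Reactants: 1 geranyl acetate [(2E)-3,7-dimethylocta-2,6-dien-1-yl acetate]
Product: 2 (2E)-5-(3,3-dimethyloxiran-2-yl)-3-methylpent-2-en-1-yl acetate (racemic at the oxirane carbon)
Conditions: mCPBA (1.05 equiv), CH2Cl2, 0 °C
Reagents that add atoms: mCPBA (3-chloroperoxybenzoic acid), OOC(=O)c1cccc(Cl)c1
Why: Prilezhaev epoxidation should take the electron-rich distal trisubstituted alkene, since the C9=C10 alkene is deactivated by the allylic acetate; the new stereocentre is destroyed in step 2.

Step 2
Reactants: 2 (2E)-5-(3,3-dimethyloxiran-2-yl)-3-methylpent-2-en-1-yl acetate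
Product: 3 (2E)-3-methyl-6-oxohex-2-en-1-yl acetate
Conditions: H5IO6, THF/H2O, 0 °C
Reagents that add atoms: none
Why: Periodic acid should hydrolyse the epoxide to the glycol and cleave it (Malaprade glycol cleavage) to the aldehyde and acetone, leaving the E alkene and the acetate untouched.

Step 3
Reactants: 3 (2E)-3-methyl-6-oxohex-2-en-1-yl acetate; 4 3-methylbuta-1,2-diene
Product: 6 (2E,6S)-6-hydroxy-3,7,7-trimethylnona-2,8-dien-1-yl acetate, via B-prenyldiisopinocampheylborane 5 (not isolated)
Conditions: (+)-Ipc2BH [from (−)-α-pinene], 4, THF, −25 °C; then 3, −78 °C; NaBO3·4H2O, THF/H2O, rt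
Reagents that add atoms: none
Why: Hydroboration of the allene gives prenylborane 5, which should add to the aldehyde through a closed chair (Zimmerman–Traxler) transition state with allylic transposition (asymmetric reverse prenylboration), forming C3–C4, the gem-dimethyl carbon and the vinyl group. The isopinocampheyl groups of the (−)-α-pinene series direct attack to the Re face and so set 3S; the acetate survives −78 °C and the mild perborate work-up.

Step 4
Reactants: 6 (2E,6S)-6-hydroxy-3,7,7-trimethylnona-2,8-dien-1-yl acetate
Product: 7 (2E,6S)-3,7,7-trimethylnona-2,8-diene-1,6-diyl diacetate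
Conditions: Ac2O, pyridine, DMAP (cat.), CH2Cl2, rt
Reagents that add atoms: acetic anhydride, CC(=O)OC(C)=O
Why: DMAP-catalysed acylation should cap the hindered C3 hydroxyl with a small group that tolerates the Lewis acid of step 9 and is removed by the hydride used there.

Step 5
Reactants: 7 (2E,6S)-3,7,7-trimethylnona-2,8-diene-1,6-diyl diacetate; 8 4,4,5,5-tetramethyl-2-vinyl-1,3,2-dioxaborolane
Product: 9 (2E,6S,8E)-3,7,7-trimethyl-9-(4,4,5,5-tetramethyl-1,3,2-dioxaborolan-2-yl)nona-2,8-diene-1,6-diyl diacetate
Conditions: second-generation Hoveyda–Grubbs catalyst (5 mol %), 8 (4 equiv), CH2Cl2, 40 °C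
Reagents that add atoms: none
Why: Olefin cross-metathesis should engage only the monosubstituted alkene, which cannot homodimerise beside the quaternary carbon, while the trisubstituted C9=C10 alkene is inert; the bulky boryl and tert-alkyl ends should give the E alkenylboronate.

Step 6
Reactants: 9 (2E,6S,8E)-3,7,7-trimethyl-9-(4,4,5,5-tetramethyl-1,3,2-dioxaborolan-2-yl)nona-2,8-diene-1,6-diyl diacetate
Product: 10 (1E,4S,7E)-9-hydroxy-3,3,7-trimethyl-1-(4,4,5,5-tetramethyl-1,3,2-dioxaborolan-2-yl)nona-1,7-dien-4-yl acetate
Conditions: K2CO3 (0.2 equiv), MeOH, 0 °C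
Reagents that add atoms: none
Why: Base-catalysed transesterification should remove the unhindered primary allylic acetate much faster than the secondary acetate flanked by the quaternary carbon; the pinacol boronate is stable to these conditions.

Step 7
Reactants: 10 (1E,4S,7E)-9-hydroxy-3,3,7-trimethyl-1-(4,4,5,5-tetramethyl-1,3,2-dioxaborolan-2-yl)nona-1,7-dien-4-yl acetate; 11 methyl prop-2-yn-1-yl carbonate
Product: 12 (2E,6S,8E)-1-hydroxy-3,7,7-trimethyldodeca-2,8,10,11-tetraen-6-yl acetate
Conditions: Pd(PPh3)4 (5 mol %), THF, 60 °C
Reagents that add atoms: none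
Why: SN2′ oxidative addition of zerovalent palladium to the propargylic carbonate, with loss of CO2, gives an allenylpalladium methoxide. Its methoxide should assist transmetalation of the alkenylboronate without added base, and reductive elimination at the allenyl terminus gives the vinylallene with the E alkene retained (Suzuki–Miyaura-type coupling of propargylic carbonates).

Step 8
Reactants: 12 (2E,6S,8E)-1-hydroxy-3,7,7-trimethyldodeca-2,8,10,11-tetraen-6-yl acetate
Product: 13 (2E,6S,8E)-3,7,7-trimethyl-1-oxododeca-2,8,10,11-tetraen-6-yl acetate
Conditions: MnO2 (activated, excess), CH2Cl2, rt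
Reagents that add atoms: none
Why: MnO2 should oxidise only the allylic alcohol, giving the E enal that serves as the activated dienophile, without touching the vinylallene or the acetate.

Step 9
Reactants: 13 (2E,6S,8E)-3,7,7-trimethyl-1-oxododeca-2,8,10,11-tetraen-6-yl acetate
Product: 15 (2S,4aS,5S,8aR)-5-(hydroxymethyl)-1,1,4a-trimethyl-6-methylidene-1,2,3,4,4a,5,6,8a-octahydronaphthalen-2-ol, via cycloadduct aldehyde 14 (not isolated)
Conditions: Me2AlCl (2.5 equiv), CH2Cl2, −78 → −20 °C; then iBu2AlH (6 equiv), −78 → 0 °C; aq. potassium sodium tartrate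
Reagents that add atoms: none
Why: Me2AlCl binds the enal carbonyl and lowers the LUMO of C9=C10, and the s-cis vinylallene C5=C6–C7=C8 should add across it in a concerted, asynchronous intramolecular Diels–Alder reaction that forms C5–C10 and C8–C9 and leaves the orthogonal C8=C12 bond as the exocyclic methylene; the closest known types are Lewis-acid-promoted cycloadditions of 1,3,9-decatrienals and intramolecular Diels–Alder reactions of vinylallenes. Ring A closes in the fused mode through the four-atom tether C4–C3–C2–C1 in a chair-like arrangement, and ring B is the cyclohexene made by the cycloaddition itself. The cis relation of the C10 methyl and the C9 formyl group follows from the E geometry of the dienophile under suprafacial addition. The trans ring fusion (C5–H anti to C10–CH3) follows from the endo placement of the aluminium-bound formyl group with the tether exo, a preference that Lewis acids reinforce. The absolute sense at C5, C9 and C10 is relayed from C3, because the chair with the acetoxy group equatorial leads to the 5R,9S,10S adduct while the other trans-fused chair needs it axial. The step therefore needs endo over exo selectivity and equatorial over axial discrimination; the latter is modest beside the gem-dimethyl carbon, and the low temperature is relied on to amplify it. Reactivity is helped by the vinylallene, which has no inside substituent at C8 and releases allene strain, by the gem-dimethyl group that favours the folded tether, and by quaternary C4, which rules out a [1,5]-hydrogen shift of the vinylallene. iBu2AlH then reduces the aluminium-bound aldehyde 14 in the flask, before it can epimerise at C9 or move into conjugation, and cleaves the acetate to give the diol.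

Step 10
Reactants: 15 (2S,4aS,5S,8aR)-5-(hydroxymethyl)-1,1,4a-trimethyl-6-methylidene-1,2,3,4,4a,5,6,8a-octahydronaphthalen-2-ol; 16 7-hydroxy-2H-chromen-2-one (umbelliferone)
Product: 17 7-{[(1S,4aR,6S,8aS)-6-hydroxy-5,5,8a-trimethyl-2-methylidene-1,2,4a,5,6,7,8,8a-octahydronaphthalen-1-yl]methoxy}-2H-chromen-2-one
Conditions: PPh3, DIAD, THF, 0 °C → rt
Reagents that add atoms: none
Why: The Mitsunobu reaction should activate only the primary C11 hydroxyl, since the C3 hydroxyl beside the quaternary carbon is too hindered, and the acidic phenol displaces the oxyphosphonium under neutral conditions that spare the lactone and the diene.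

## Compound list

1 | geranyl acetate, (2E)-3,7-dimethylocta-2,6-dien-1-yl acetate | CC(C)=CCC/C(C)=C/COC(C)=O | starting material
2 | (2E)-5-(3,3-dimethyloxiran-2-yl)-3-methylpent-2-en-1-yl acetate (racemic at the oxirane carbon) | CC1(C)OC1CC/C(C)=C/COC(C)=O | intermediate
3 | (2E)-3-methyl-6-oxohex-2-en-1-yl acetate | O=CCC/C(C)=C/COC(C)=O | intermediate
4 | 3-methylbuta-1,2-diene | CC(C)=C=C | starting material
5 | B-(3-methylbut-2-en-1-yl)diisopinocampheylborane of the (−)-α-pinene series (not isolated) | CC(C)=CCB([C@H]1C[C@H]2C[C@@H]([C@@H]1C)C2(C)C)[C@H]1C[C@H]2C[C@@H]([C@@H]1C)C2(C)C | intermediate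
6 | (2E,6S)-6-hydroxy-3,7,7-trimethylnona-2,8-dien-1-yl acetate | C=CC(C)(C)[C@@H](O)CC/C(C)=C/COC(C)=O | intermediate
7 | (2E,6S)-3,7,7-trimethylnona-2,8-diene-1,6-diyl diacetate | C=CC(C)(C)[C@@H](OC(C)=O)CC/C(C)=C/COC(C)=O | intermediate
8 | 4,4,5,5-tetramethyl-2-vinyl-1,3,2-dioxaborolane | C=CB1OC(C)(C)C(C)(C)O1 | starting material
9 | (2E,6S,8E)-3,7,7-trimethyl-9-(4,4,5,5-tetramethyl-1,3,2-dioxaborolan-2-yl)nona-2,8-diene-1,6-diyl diacetate | CC1(C)OB(/C=C/C(C)(C)[C@@H](OC(C)=O)CC/C(C)=C/COC(C)=O)OC1(C)C | intermediate
10 | (1E,4S,7E)-9-hydroxy-3,3,7-trimethyl-1-(4,4,5,5-tetramethyl-1,3,2-dioxaborolan-2-yl)nona-1,7-dien-4-yl acetate | CC1(C)OB(/C=C/C(C)(C)[C@@H](OC(C)=O)CC/C(C)=C/CO)OC1(C)C | intermediate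
11 | methyl prop-2-yn-1-yl carbonate | C#CCOC(=O)OC | starting material
12 | (2E,6S,8E)-1-hydroxy-3,7,7-trimethyldodeca-2,8,10,11-tetraen-6-yl acetate | C=C=C/C=C/C(C)(C)[C@@H](OC(C)=O)CC/C(C)=C/CO | intermediate
13 | (2E,6S,8E)-3,7,7-trimethyl-1-oxododeca-2,8,10,11-tetraen-6-yl acetate | C=C=C/C=C/C(C)(C)[C@@H](OC(C)=O)CC/C(C)=C/C=O | intermediate
14 | (2S,4aS,5S,8aR)-5-formyl-1,1,4a-trimethyl-6-methylidene-1,2,3,4,4a,5,6,8a-octahydronaphthalen-2-yl acetate (not isolated) | C=C1C=C[C@H]2C(C)(C)[C@@H](OC(C)=O)CC[C@]2(C)[C@H]1C=O | intermediate
15 | (2S,4aS,5S,8aR)-5-(hydroxymethyl)-1,1,4a-trimethyl-6-methylidene-1,2,3,4,4a,5,6,8a-octahydronaphthalen-2-ol | C=C1C=C[C@H]2C(C)(C)[C@@H](O)CC[C@]2(C)[C@H]1CO | intermediate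
16 | 7-hydroxy-2H-chromen-2-one (umbelliferone) | O=c1ccc2ccc(O)cc2o1 | starting material
17 | 7-{[(1S,4aR,6S,8aS)-6-hydroxy-5,5,8a-trimethyl-2-methylidene-1,2,4a,5,6,7,8,8a-octahydronaphthalen-1-yl]methoxy}-2H-chromen-2-one | C=C1C=C[C@H]2C(C)(C)[C@@H](O)CC[C@]2(C)[C@H]1COc1ccc2ccc(=O)oc2c1 | target

## Step count and least certain steps

Total: 10 steps. Longest linear sequence: 10 steps (1 → 17).

**Step 9 (key step).** The most likely failure is insufficient facial discrimination between the two trans-fused chair transition states. The equatorial preference of the C3 acetoxy group is small next to the gem-dimethyl carbon, and the developing 1,3-diaxial C4/C10 methyl interaction slows the cyclisation, so exo closure or Lewis-acid-induced oligomerisation of the vinylallene may compete. The fallback moves stereocontrol from C3 to a catalyst; it sets out from 12 and comes back at 15. Methanolysis of the remaining acetate (NaOMe, MeOH, 40 °C) should give (2E,6S,8E)-3,7,7-trimethyldodeca-2,8,10,11-tetraene-1,6-diol F1. Dess–Martin periodinane should oxidise both hydroxyls to the achiral keto enal (2E,8E)-3,7,7-trimethyl-6-oxododeca-2,8,10,11-tetraenal F2, in which C3 is trigonal, so the chair preference no longer matters and the tether is less strained. A prolinol-derived chiral oxazaborolidinium Lewis acid, in the enantiomer that exposes the required enal face, should then give (1S,4aR,8aS)-5,5,8a-trimethyl-2-methylidene-6-oxo-1,2,4a,5,6,7,8,8a-octahydronaphthalene-1-carbaldehyde F3. NaBH4 (MeOH, −20 °C) should reduce the aldehyde and, by axial hydride delivery from the α face, the C3 ketone to the equatorial 3β-alcohol, giving 15.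

**Step 5.** Turnover of the ruthenium carbene at the alkene beside the quaternary carbon may be slow, so catalyst decay can outrun conversion. The fallback replaces metathesis by hydroxyl-directed oxidative cleavage and a chromium olefination; it sets out from 6 and comes back at 9. Directed epoxidation of the homoallylic vinyl group (VO(acac)2, tBuOOH, CH2Cl2) should give (2E,6S)-6-hydroxy-3,7-dimethyl-7-(oxiran-2-yl)oct-2-en-1-yl acetate F4. Acetylation should give (2E,6S)-3,7-dimethyl-7-(oxiran-2-yl)oct-2-ene-1,6-diyl diacetate F5. H5IO6 should cleave the epoxide to (2E,6S)-3,7,7-trimethyl-8-oxooct-2-ene-1,6-diyl diacetate F6. Takai–Utimoto boryl-olefination (CrCl2, LiI, Cl2CHBpin, THF; divalent chromium) should convert the non-enolisable aldehyde into the E alkenylboronate 9.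

**Step 7.** Regiocontrol may be lost at the allenyl/propargyl palladium intermediate, giving a skipped enyne, and transmetalation of the pinacol boronate without base may be slow. The fallback forms the allene by copper-mediated homologation instead; it sets out from 10 and comes back at 12. Suzuki–Miyaura coupling with (bromoethynyl)trimethylsilane (Pd(PPh3)4, K3PO4, THF/H2O) should give (2E,6S,8E)-1-hydroxy-3,7,7-trimethyl-11-(trimethylsilyl)undeca-2,8-dien-10-yn-6-yl acetate F7. K2CO3 in MeOH at 0 °C should give the terminal enyne (2E,6S,8E)-1-hydroxy-3,7,7-trimethylundeca-2,8-dien-10-yn-6-yl acetate F8. Crabbé homologation ((CH2O)n, CuI, Cy2NH, dioxane, 100 °C) should give 12.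

**Step 10.** Displacement at the β-branched primary carbon is slow, so elimination across C9–C11 from the oxyphosphonium intermediate, through the doubly allylic H9, may compete. The fallback forms the aryl–oxygen bond instead of the alkyl–oxygen bond; it sets out from 15 and comes back at 17. Palladium-catalysed C–O coupling of the primary hydroxyl of 15 with 7-bromo-2H-chromen-2-one ([Pd(allyl)Cl]2, a bulky biaryl di-tert-butylphosphine, Cs2CO3, toluene, 80 °C) should give 17 directly; this fallback makes no new intermediate (entry F0).

## Further compounds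

F1 | step 9 | (2E,6S,8E)-3,7,7-trimethyldodeca-2,8,10,11-tetraene-1,6-diol | C=C=C/C=C/C(C)(C)[C@@H](O)CC/C(C)=C/CO
F2 | step 9 | (2E,8E)-3,7,7-trimethyl-6-oxododeca-2,8,10,11-tetraenal | C=C=C/C=C/C(C)(C)C(=O)CC/C(C)=C/C=O
F3 | step 9 | (1S,4aR,8aS)-5,5,8a-trimethyl-2-methylidene-6-oxo-1,2,4a,5,6,7,8,8a-octahydronaphthalene-1-carbaldehyde | C=C1C=C[C@H]2C(C)(C)C(=O)CC[C@]2(C)[C@H]1C=O
F4 | step 5 | (2E,6S)-6-hydroxy-3,7-dimethyl-7-(oxiran-2-yl)oct-2-en-1-yl acetate (epimers at the oxirane carbon) | C1OC1C(C)(C)[C@@H](O)CC/C(C)=C/COC(C)=O
F5 | step 5 | (2E,6S)-3,7-dimethyl-7-(oxiran-2-yl)oct-2-ene-1,6-diyl diacetate (epimers at the oxirane carbon) | C1OC1C(C)(C)[C@@H](OC(C)=O)CC/C(C)=C/COC(C)=O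
F6 | step 5 | (2E,6S)-3,7,7-trimethyl-8-oxooct-2-ene-1,6-diyl diacetate | O=CC(C)(C)[C@@H](OC(C)=O)CC/C(C)=C/COC(C)=O
F7 | step 7 | (2E,6S,8E)-1-hydroxy-3,7,7-trimethyl-11-(trimethylsilyl)undeca-2,8-dien-10-yn-6-yl acetate | C[Si](C)(C)C#C/C=C/C(C)(C)[C@@H](OC(C)=O)CC/C(C)=C/CO
F8 | step 7 | (2E,6S,8E)-1-hydroxy-3,7,7-trimethylundeca-2,8-dien-10-yn-6-yl acetate | C#C/C=C/C(C)(C)[C@@H](OC(C)=O)CC/C(C)=C/CO
F0 | step 10 | none | none
A1 | alternative 1 | 7-{[(2E,6E)-9-[(2S)-3,3-dimethyloxiran-2-yl]-3,7-dimethylnona-2,6-dien-1-yl]oxy}-2H-chromen-2-one | CC1(C)O[C@H]1CC/C(C)=C/CC/C(C)=C/COc1ccc2ccc(=O)oc2c1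
A2 | alternative 1 | 7-{[(1S,4aR,6S,8aS)-6-hydroxy-5,5,8a-trimethyl-2-methylidenedecahydronaphthalen-1-yl]methoxy}-2H-chromen-2-one | C=C1CC[C@H]2C(C)(C)[C@@H](O)CC[C@]2(C)[C@H]1COc1ccc2ccc(=O)oc2c1
A3 | alternative 2 | (8aS)-8a-methyl-3,4,8,8a-tetrahydronaphthalene-1,6(2H,7H)-dione (Wieland–Miescher ketone) | C[C@]12CCC(=O)C=C1CCCC2=O
A4 | alternative 2 | (4aS,6S,8aS)-6-hydroxy-5,5,8a-trimethyloctahydronaphthalen-1(2H)-one | O=C1CCC[C@H]2C(C)(C)[C@@H](O)CC[C@]12C
A5 | alternative 3 | 7-{[2-(4-hydroxy-1,3,3-trimethyl-2-vinylcyclohexyl)-3-methylidenepent-4-en-1-yl]oxy}-2H-chromen-2-one with the target configuration at C3, C5, C9 and C10 | C=C[C@H]1C(C)(C)[C@@H](O)CC[C@]1(C)[C@H](C(=C)C=C)COc1ccc2ccc(=O)oc2c1
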